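**Retrosynthetic overview**
- The target is reached from the enal butenolide by 1,2-reduction of the aldehyde and acetylation; both side-chain ends are otherwise already in place.
- Key disconnection: the lactone O1–C5 bond and the C3=C4 double bond of the butenolide. This leads back to three simple pieces: a terminal alkyne (C4, C5 and the C5 side chain), cyclobut-1-ene-1-carboxylic acid (O1, C2, C3 and the three chain carbons next to C3) and methacrolein.
- Enabling feature: C5 is an allylic C–O stereocentre next to the ring alkene C4=C3, so the ring is a cyclised branched allylic ester. In addition, C3 together with the CH2–CH2–CH= unit of its side chain is a ring-opened cyclobutene whose former C=C is shared between the ring alkene and the side-chain alkene.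
- The alkyne comes from geranyl acetate by cleavage of the 6,7-alkene and one-carbon homologation.
- Ring order: the butenolide is the only ring of the target and is closed in the key step; the cyclobutene is a temporary ring that is opened in the same step.

Key step: step 5

Assumptions: cyclobut-1-ene-1-carboxylic acid is taken as commercially available. The (R,R) antipode of Cp-DIOP (the DIOP analogue with a cyclopentylidene ketal) is taken to give the (S)-ester; if a first run shows the opposite sense, the (S,S) ligand is used instead.

**Route**

Step 1
Reactants: 1 geranyl acetate, (2E)-3,7-dimethylocta-2,6-dien-1-yl acetate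
Product: 2 (2E)-5-(3,3-dimethyloxiran-2-yl)-3-methylpent-2-en-1-yl acetate (racemic epoxide)
Conditions: mCPBA (1.05 equiv), CH2Cl2, 0 °C
Reagents that add atoms: mCPBA, OOC(=O)c1cccc(Cl)c1
Why: Prilezhaev epoxidation is electrophilic, so the peracid should take the electron-rich 6,7-alkene and leave the 2,3-alkene, which the allylic acetate deactivates; the new stereocentre forms racemic and is destroyed in step 2.

Step 2
Reactants: 2 (2E)-5-(3,3-dimethyloxiran-2-yl)-3-methylpent-2-en-1-yl acetate
Product: 3 (2E)-3-methyl-6-oxohex-2-en-1-yl acetate
Conditions: H5IO6 (1.2 equiv), THF/H2O, 0 °C to rt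
Reagents that add atoms: none
Why: Periodic acid should hydrolyse the epoxide to the glycol (water entering at the tertiary carbon) and cleave it in the same flask (Malaprade glycol cleavage), so the aldehyde keeps the former epoxide oxygen and the acetate survives the mildly acidic medium.

Step 3
Reactants: 3 (2E)-3-methyl-6-oxohex-2-en-1-yl acetate
Product: 4 (2E)-3-methylhept-2-en-6-yn-1-ol
Conditions: dimethyl (1-diazo-2-oxopropyl)phosphonate (1.3 equiv), K2CO3 (2.5 equiv), MeOH, 0 °C to rt, 16 h
Reagents that add atoms: dimethyl (1-diazo-2-oxopropyl)phosphonate, CC(=O)C(=[N+]=[N-])P(=O)(OC)OC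
Why: Seyferth–Gilbert homologation in the Ohira–Bestmann variant should turn the aldehyde into the terminal alkyne through the diazoalkene and a 1,2-hydride shift of the alkylidene carbene, and the same K2CO3/MeOH is used on purpose to methanolyse the acetate completely so that one product results.

Step 4
Reactants: 4 (2E)-3-methylhept-2-en-6-yn-1-ol
Product: 5 (2E)-3-methylhept-2-en-6-yn-1-yl acetate
Conditions: Ac2O, pyridine, DMAP (cat.), CH2Cl2, 0 °C to rt
Reagents that add atoms: acetic anhydride, CC(=O)OC(C)=O
Why: DMAP-catalysed acetylation (nucleophilic acyl substitution) of the primary allylic alcohol; the terminal alkyne is inert.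

Step 5
Reactants: 5 (2E)-3-methylhept-2-en-6-yn-1-yl acetate; 6 cyclobut-1-ene-1-carboxylic acid; 7 methacrolein (2-methylprop-2-enal)
Product: 10 (5S)-5-[(2E)-4-acetoxy-2-methylbut-2-en-1-yl]-3-[(3E)-4-methyl-5-oxopent-3-en-1-yl]furan-2(5H)-one, via branched allylic ester 8 (not isolated), via butenyl butenolide 9 (not isolated)
Conditions: 6 (1.2 equiv), [Rh(cod)Cl]2 (2.5 mol %), (R,R)-Cp-DIOP (5 mol %), ClCH2CH2Cl, 60 °C; then, same flask, 7 (8 equiv), second-generation Hoveyda–Grubbs catalyst RuCl2(H2IMes)(=CH-C6H4-2-OiPr) (2 × 4 mol %), 45 °C, slow argon stream
Reagents that add atoms: none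
Why: Proposed new method: two catalytic cycles are run as a relay in one flask: a rhodium hydride carboxylate, formed by oxidative addition of the O–H bond of 6 to monovalent rhodium, isomerises the terminal alkyne of 5 to the allene and hydrometalates it to a π-allyl rhodium carboxylate, whose C–O reductive elimination at the substituted terminus gives ester 8 (bond O1–C5); the ruthenium alkylidene then loads on the new vinyl group, adds across the strained cyclobutene alkene and cycloreverts, which closes the butenolide at C3=C4 (9) and leaves a carbene or terminal alkene at the former cyclobutene CH that 7 caps as the (E)-enal. The closest known reaction types are the rhodium-catalysed redox-neutral coupling of terminal alkynes with carboxylic acids to branched allylic esters, ring-closing metathesis of allylic 2-alkylacrylates to 3-alkylbutenolides, tandem ring-opening/ring-closing metathesis of cyclobutenes and cross-metathesis with methacrolein; new are their union in one flask and a cyclobut-1-enecarboxylate as the metathesis partner. The only ring closed is the five-membered lactone, closed by ring-closing metathesis (metallacyclobutane from the C4 alkylidene and the cyclobutene alkene, then cycloreversion), with relief of cyclobutene strain as the driving force. The C5 stereocentre is set in the C–O bond-forming reductive elimination under control of the C2-symmetric diphosphine on rhodium and is not touched by the metathesis. The step needs branched over linear regioselectivity (inherent to the π-allyl rhodium carboxylate), selection of the vinyl/cyclobutene pair over the two trisubstituted alkenes (secured by their substitution and by ring size, every alternative closure being a four- or eight-membered ring) and E geometry in the enal (expected from thermodynamic control in cross-metathesis with the 1,1-disubstituted enal).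

Step 6
Reactants: 10 (5S)-5-[(2E)-4-acetoxy-2-methylbut-2-en-1-yl]-3-[(3E)-4-methyl-5-oxopent-3-en-1-yl]furan-2(5H)-one
Product: 11 (5S)-5-[(2E)-4-acetoxy-2-methylbut-2-en-1-yl]-3-[(3E)-5-hydroxy-4-methylpent-3-en-1-yl]furan-2(5H)-one
Conditions: NaBH4 (0.5 equiv), CeCl3·7H2O (1.1 equiv), MeOH, −78 °C; aq. NH4Cl
Reagents that add atoms: none
Why: Luche reduction: the cerium-activated methoxyborohydride should add 1,2 to the aldehyde at low temperature much faster than it attacks the conjugated lactone, the acetate or C5–H.

Step 7
Reactants: 11 (5S)-5-[(2E)-4-acetoxy-2-methylbut-2-en-1-yl]-3-[(3E)-5-hydroxy-4-methylpent-3-en-1-yl]furan-2(5H)-one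
Product: 12 (5S)-5-[(2E)-4-acetoxy-2-methylbut-2-en-1-yl]-3-[(3E)-5-acetoxy-4-methylpent-3-en-1-yl]furan-2(5H)-one (target)
Conditions: Ac2O (1.5 equiv), pyridine, DMAP (5 mol %), CH2Cl2, 0 °C
Reagents that add atoms: acetic anhydride, CC(=O)OC(C)=O
Why: DMAP-catalysed acetylation of the primary allylic alcohol under weakly basic conditions that should neither epimerise C5 nor move the butenolide alkene.

**Compound list**
1 | geranyl acetate, (2E)-3,7-dimethylocta-2,6-dien-1-yl acetate | CC(=O)OC/C=C(\C)CCC=C(C)C | starting material
2 | (2E)-5-(3,3-dimethyloxiran-2-yl)-3-methylpent-2-en-1-yl acetate (racemic) | CC(=O)OC/C=C(\C)CCC1OC1(C)C | intermediate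
3 | (2E)-3-methyl-6-oxohex-2-en-1-yl acetate | CC(=O)OC/C=C(\C)CCC=O | intermediate
4 | (2E)-3-methylhept-2-en-6-yn-1-ol | OC/C=C(\C)CCC#C | intermediate
5 | (2E)-3-methylhept-2-en-6-yn-1-yl acetate | CC(=O)OC/C=C(\C)CCC#C | intermediate
6 | cyclobut-1-ene-1-carboxylic acid | OC(=O)C1=CCC1 | starting material
7 | methacrolein, 2-methylprop-2-enal | CC(=C)C=O | starting material
8 | (3S,5E)-7-acetoxy-5-methylhepta-1,5-dien-3-yl cyclobut-1-ene-1-carboxylate | CC(=O)OC/C=C(\C)C[C@@H](C=C)OC(=O)C1=CCC1 | intermediate (not isolated)
9 | (5S)-5-[(2E)-4-acetoxy-2-methylbut-2-en-1-yl]-3-(but-3-en-1-yl)furan-2(5H)-one | CC(=O)OC/C=C(\C)C[C@H]1C=C(CCC=C)C(=O)O1 | intermediate (not isolated)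
10 | (5S)-5-[(2E)-4-acetoxy-2-methylbut-2-en-1-yl]-3-[(3E)-4-methyl-5-oxopent-3-en-1-yl]furan-2(5H)-one | CC(=O)OC/C=C(\C)C[C@H]1C=C(CC/C=C(\C)C=O)C(=O)O1 | intermediate
11 | (5S)-5-[(2E)-4-acetoxy-2-methylbut-2-en-1-yl]-3-[(3E)-5-hydroxy-4-methylpent-3-en-1-yl]furan-2(5H)-one | CC(=O)OC/C=C(\C)C[C@H]1C=C(CC/C=C(\C)CO)C(=O)O1 | intermediate
12 | (5S)-5-[(2E)-4-acetoxy-2-methylbut-2-en-1-yl]-3-[(3E)-5-acetoxy-4-methylpent-3-en-1-yl]furan-2(5H)-one | CC(=O)OC/C=C(\C)C[C@H]1C=C(CC/C=C(\C)COC(C)=O)C(=O)O1 | target

**Step count and risks**
Total step count: 7. Longest linear sequence: 7 steps (1 to 12); 6 and 7 enter in step 5.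

Steps most likely to fail:

1. Step 5 (Proposed new method). Several processes could defeat it:
 - β-hydride elimination from the π-allyl rhodium intermediate toward a conjugated triene instead of C–O bond formation, because the neighbouring CH2 is also allylic;
 - deactivation of the ruthenium carbene by rhodium and phosphine left in the flask;
 - ring-opening of the cyclobutene to a sluggish ester-substituted carbene that ends in oligomers;
 - insufficient or opposite enantioselection.

 The fallback uses only known reaction types, with isolation after each. It sets out from 5. Commercial diethyl 2-(but-3-en-1-yl)malonate is saponified (KOH, EtOH/H2O, then HCl) to 2-(but-3-en-1-yl)propanedioic acid F1. Mannich-type decarboxylative methylenation (paraformaldehyde, Et2NH, EtOAc, reflux) converts this into 2-methylidenehex-5-enoic acid F2. The rhodium-catalysed coupling of F2 with 5 ([Rh(cod)Cl]2, (R,R)-Cp-DIOP, ClCH2CH2Cl, 60 °C) should give (3S,5E)-7-acetoxy-5-methylhepta-1,5-dien-3-yl 2-methylidenehex-5-enoate F3, which is isolated and freed from rhodium and phosphine. Treatment of F3 with the second-generation Grubbs catalyst RuCl2(H2IMes)(PCy3)(=CHPh) and 7 in dilute CH2Cl2 at 40 °C should close the butenolide by ordinary ring-closing metathesis between the vinyl group and the acrylate methylidene, and cap the butenyl end by cross-metathesis. The fallback comes back to the route at 10.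

2. Step 6. Conjugate hydride delivery to the enal or the butenolide, opening of the lactone by methoxide, or epimerisation at C5 and alkene migration in the basic borate medium could compete with the 1,2-reduction. The fallback replaces the hydride reagent by a biocatalytic reduction with an alcohol dehydrogenase (ketoreductase class; NADPH recycled with glucose and glucose dehydrogenase; phosphate buffer pH 7, DMSO cosolvent, 30 °C). Such enzymes reduce only the aldehyde and work at neutral pH. The fallback sets out from 10 and comes back at 11; it makes no compound outside the list (entry F0).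

3. Step 3. Base-mediated aldol self-condensation of the enolisable aldehyde could outrun addition of the diazophosphonate anion, and incomplete methanolysis of the acetate could leave a mixture. The fallback is a Corey–Fuchs sequence that sets out from 3. CBr4 and PPh3 (CH2Cl2, 0 °C) should give (2E)-7,7-dibromo-3-methylhepta-2,6-dien-1-yl acetate F4. n-BuLi (4.5 equiv, THF, −78 to 0 °C, then aq. NH4Cl) converts the dibromoalkene into the alkyne and removes the acetyl group at the same time. The fallback comes back at 4.

**Further compounds**
F1 | step 5 | 2-(but-3-en-1-yl)propanedioic acid | OC(=O)C(CCC=C)C(=O)O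
F2 | step 5 | 2-methylidenehex-5-enoic acid | C=C(CCC=C)C(=O)O
F3 | step 5 | (3S,5E)-7-acetoxy-5-methylhepta-1,5-dien-3-yl 2-methylidenehex-5-enoate | CC(=O)OC/C=C(\C)C[C@@H](C=C)OC(=O)C(=C)CCC=C
F0 | step 6 | none | none
F4 | step 3 | (2E)-7,7-dibromo-3-methylhepta-2,6-dien-1-yl acetate | CC(=O)OC/C=C(\C)CCC=C(Br)Br
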